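The atoms carry prostanoid numbers: C1 is the ester carbon, the ring is C8–C12, C20 is the chain methyl. Retrosynthesis: take the silyl group off O12, cut C6–C7 (Suzuki–Miyaura) and C7=C8 (formylation), then cut the ring bonds C8–C9 and C11–C12 together.
The double cut is possible because the ring is a 4-hydroxycyclopent-2-enone. C9=O and C12–OH stand 1,4 across C10=C11, so a C9–C10–C11 acylsilane can be clipped onto the C8/C12 enolate of (Z)-dec-4-en-2-one. In that acylsilane the silicon on C9 switches polarity by Brook rearrangement, PhS on C11 anchors the anion and later leaves, and Cl already sits on C10.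
Forward: acylsilane 5 (three steps from methoxyallene) and enol silane 9 (two steps from (Z)-non-3-en-1-ol) give the only ring in step 6. Removing the silicon and sulfur helpers then gives the 2-chloro-4-hydroxycyclopentenone. C7 and the C1–C6 chain are joined last.
Stereochemistry: C12 forms as a racemate in step 6. It becomes single-handed through reagent-controlled CBS reduction of C9=O, separation of the two diastereomers and reoxidation. 14Z comes from the starting alcohol, 5E from syn hydroboration, and 7Z from a lithium-chelated Z enol triflate that is coupled with retention.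

Key step: step 6

Remark: racemic compounds are written with C12 (and C11) undefined in their SMILES; from 16 onward every SMILES is a single enantiomer.

Step 1
Reactants: 1 methoxyallene
Product: 3 tert-butyl[1-methoxy-3-(phenylsulfanyl)propa-1,2-dienyl]dimethylsilane (racemic), via 1-silylated methoxyallene 2 (not isolated)
Conditions: n-BuLi, THF, −78 °C; t-BuMe2SiCl, −78 → 0 °C; n-BuLi, −78 °C; PhSSPh, −78 → 0 °C; H2O
Reagents that add atoms: tert-butyldimethylsilyl chloride CC(C)(C)[Si](C)(C)Cl; diphenyl disulfide c1ccc(cc1)SSc1ccccc1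
Why: Sequential lithiation and electrophilic trapping of an alkoxyallene is the standard entry to 1-silyl-3-substituted alkoxyallenes, the first deprotonation going to C1 next to oxygen and the second to the only remaining acidic allenic position C3.

Step 2
Reactants: 3 tert-butyl[1-methoxy-3-(phenylsulfanyl)propa-1,2-dienyl]dimethylsilane
Product: 4 (E)-1-[tert-butyl(dimethyl)silyl]-3-(phenylsulfanyl)prop-2-en-1-one
Conditions: 1 M H2SO4, THF, 0 → 23 °C
Reagents that add atoms: water O
Why: Acid hydrolysis of the silyl-substituted enol ether (protonation of the central allene carbon, capture of the oxocarbenium carbon by water, loss of methanol) unmasks the acylsilane, and the reversible steps should drain to the E vinylogous thioester because thiol adds back to wrongly opened material whereas dilute methanol does not.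

Step 3
Reactants: 4 (E)-1-[tert-butyl(dimethyl)silyl]-3-(phenylsulfanyl)prop-2-en-1-one
Product: 5 (Z)-1-[tert-butyl(dimethyl)silyl]-2-chloro-3-(phenylsulfanyl)prop-2-en-1-one
Conditions: N-chlorosuccinimide, CH2Cl2, 0 → 23 °C, dark
Reagents that add atoms: N-chlorosuccinimide O=C1CCC(=O)N1Cl
Why: Electrophilic α-chlorination of a β-sulfanyl enone (the vinyl sulfide attacks the chlorine donor through C10 and the thionium ion loses the C10 proton) places chlorine only on C10 and should keep sulfur trans to the acyl group.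

Step 4
Reactants: 6 (Z)-non-3-en-1-ol
Product: 7 (Z)-non-3-enoic acid
Conditions: CrO3, H2SO4, H2O, acetone, 0 °C
Reagents that add atoms: water O
Why: Jones oxidation takes the homoallylic alcohol through its aldehyde hydrate to the acid fast enough at 0 °C that the β,γ-unsaturated aldehyde should not slip into conjugation, so the Z alkene (later C14=C15) is kept.

Step 5
Reactants: 7 (Z)-non-3-enoic acid
Product: 9 [(4Z)-deca-1,4-dien-2-yl]oxy-trimethylsilane, via trimethylsilyl ester 8 (not isolated)
Conditions: (Me3Si)2NH, 60 °C; then Cp2TiMe2, toluene, 70 °C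
Reagents that add atoms: hexamethyldisilazane C[Si](C)(C)N[Si](C)(C)C; Cp2TiMe2 C[Ti](C)(C1C=CC=C1)C1C=CC=C1
Why: Petasis methylenation of the silyl ester carbonyl gives the terminal enol silane regiospecifically and so avoids any deprotonation of the skipped enone, whose C13 protons are the most acidic ones.

Step 6
Reactants: 9 [(4Z)-deca-1,4-dien-2-yl]oxy-trimethylsilane; 5 (Z)-1-[tert-butyl(dimethyl)silyl]-2-chloro-3-(phenylsulfanyl)prop-2-en-1-one
Product: 12 4-[tert-butyl(dimethyl)silyl]oxy-3-chloro-1-[(Z)-oct-2-enyl]-2-(phenylsulfanyl)cyclopent-3-en-1-ol (racemic), via lithium enolate 10 (not isolated), via silyl alkoxide adduct 11 (not isolated)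
Conditions: 9, MeLi, THF, 0 °C; cool to −80 °C, add 5; −80 → −30 °C; AcOH
Reagents that add atoms: none
Why: The regiodefined lithium enolate 10 adds 1,2 to the acylsilane carbonyl of 5 (bond C8–C9, adduct 11), the α-silyl alkoxide undergoes a 1,2-Brook rearrangement that moves silicon from C9 to oxygen, and the resulting 1-siloxy-3-(phenylsulfanyl)allyllithium attacks the regenerated C12 ketone through its sulfur-stabilised terminus C11 (bond C11–C12). The closest known reaction type is the Brook-rearrangement-mediated [3+2] annulation of β-(phenylsulfanyl)acryloylsilanes with lithium enolates of alkyl methyl ketones, which delivers precursors of 4-alkyl-4-hydroxycyclopentenones. The cyclopentene ring closes formally 5-(enolendo)-exo-trig at the C12 carbonyl, which is workable because the charge sits on the pyramidal, sulfur-bearing C11–Li, and the same ring also results from 3-exo-trig attack of C9 followed by an oxyanion-accelerated vinylcyclopropanolate shift. C11 and C12 arise as a racemate because no chiral element is present, their relative configuration follows from the lithium-bridged compact transition state, C11 is erased in step 7 and the absolute configuration at C12 is secured in steps 9 and 10. The step needs 1,2- over 1,4-addition (secured by the donor sulfur on C11 and the very electrophilic silyl ketone), reaction at C8 and not at C13 (secured by releasing 10 from 9 without any proton source), and ring closure faster than loss of chloride from C10 (favoured because the C10–Cl bond lies in the nodal plane of the allyl anion at −80 °C).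

Step 7
Reactants: 12 4-[tert-butyl(dimethyl)silyl]oxy-3-chloro-1-[(Z)-oct-2-enyl]-2-(phenylsulfanyl)cyclopent-3-en-1-ol
Product: 14 2-chloro-4-hydroxy-4-[(Z)-oct-2-enyl]cyclopent-2-en-1-one (racemic), via sulfoxide 13 (not isolated)
Conditions: m-CPBA (1 equiv), CH2Cl2, −78 °C; then Et3N·3HF, −78 → 23 °C
Reagents that add atoms: none
Why: Chemoselective sulfide oxidation at −78 °C followed by fluoride cleavage of the enol silane gives an α-chloro-β-sulfinyl ketone that loses benzenesulfenic acid by sulfoxide elimination, which unveils C10=C11 without free thiolate that could add back.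

Step 8
Reactants: 14 2-chloro-4-hydroxy-4-[(Z)-oct-2-enyl]cyclopent-2-en-1-one
Product: 15 2-chloro-4-[(Z)-oct-2-enyl]-4-(triethylsilyloxy)cyclopent-2-en-1-one (racemic)
Conditions: Et3SiOTf, 2,6-lutidine, CH2Cl2, −78 → 0 °C
Reagents that add atoms: triethylsilyl trifluoromethanesulfonate CC[Si](CC)(CC)OS(=O)(=O)C(F)(F)F
Why: Silyl triflate silylation with a hindered pyridine base protects the tertiary C12 alcohol, so that the later enolate steps meet no alkoxide and no retro-aldol ring opening.

Step 9
Reactants: 15 2-chloro-4-[(Z)-oct-2-enyl]-4-(triethylsilyloxy)cyclopent-2-en-1-one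
Product: 16 (1R,4S)-2-chloro-4-[(Z)-oct-2-enyl]-4-(triethylsilyloxy)cyclopent-2-en-1-ol
Conditions: (S)-2-methyl-CBS-oxazaborolidine, catecholborane, toluene, −78 °C; chromatographic separation of the two diastereomers
Reagents that add atoms: none
Why: The Corey–Bakshi–Shibata reduction is reagent-controlled for α-halo enones (the chlorovinyl arm acts as the large group), so both enantiomers of 15 should give the 1R carbinol and hence two separable diastereomers, of which the (1R,4S) one carries the C12 configuration of the target.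

Step 10
Reactants: 16 (1R,4S)-2-chloro-4-[(Z)-oct-2-enyl]-4-(triethylsilyloxy)cyclopent-2-en-1-ol
Product: 17 (4S)-2-chloro-4-[(Z)-oct-2-enyl]-4-(triethylsilyloxy)cyclopent-2-en-1-one
Conditions: Dess–Martin periodinane, CH2Cl2, 0 → 23 °C
Reagents that add atoms: none
Why: Dess–Martin oxidation returns the allylic alcohol to the enone under neutral conditions that touch neither the silyl ether, the Z alkene nor C12.

Step 11
Reactants: 17 (4S)-2-chloro-4-[(Z)-oct-2-enyl]-4-(triethylsilyloxy)cyclopent-2-en-1-one
Product: 18 (4R,5Z)-2-chloro-5-(hydroxymethylidene)-4-[(Z)-oct-2-enyl]-4-(triethylsilyloxy)cyclopent-2-en-1-one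
Conditions: LiN(iPr)2, THF, −78 °C; HCO2CH2CF3, −78 °C; AcOH
Reagents that add atoms: 2,2,2-trifluoroethyl formate O=COCC(F)(F)F
Why: Kinetic deprotonation at C8, the only enolisable position of the cross-conjugated ketone, followed by Claisen-type formylation with the activated formate installs C7, and the product should rest as the hydrogen-bonded Z enol.

Step 12
Reactants: 18 (4R,5Z)-2-chloro-5-(hydroxymethylidene)-4-[(Z)-oct-2-enyl]-4-(triethylsilyloxy)cyclopent-2-en-1-one
Product: 19 (Z)-[(5R)-3-chloro-2-oxo-5-[(Z)-oct-2-enyl]-5-(triethylsilyloxy)cyclopent-3-en-1-ylidene]methyl trifluoromethanesulfonate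
Conditions: LiN(SiMe3)2, THF, −78 °C; N-(5-chloropyridin-2-yl)bis(trifluoromethanesulfonimide), −78 → −20 °C; AcOH
Reagents that add atoms: N-(5-chloropyridin-2-yl)bis(trifluoromethanesulfonimide) O=S(=O)(N(c1ccc(Cl)cn1)S(=O)(=O)C(F)(F)F)C(F)(F)F
Why: O-Triflation of the U-shaped lithium chelate, in which the oxygen on C7 is held syn to the C9 carbonyl and away from the quaternary C12, should fix the Z enol triflate geometry.

Step 13
Reactants: 20 methyl hex-5-ynoate
Product: 21 methyl (E)-6-(4,4,5,5-tetramethyl-1,3,2-dioxaborolan-2-yl)hex-5-enoate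
Conditions: pinacolborane, Cp2ZrHCl (cat.), Et3N (cat.), neat, 60 °C
Reagents that add atoms: pinacolborane [H]B1OC(C)(C)C(C)(C)O1
Why: Zirconocene-hydride-catalysed syn hydroboration of the terminal alkyne gives the E alkenylboronate and thereby the 5E geometry, the ester being inert.

Step 14
Reactants: 19 (Z)-[(5R)-3-chloro-2-oxo-5-[(Z)-oct-2-enyl]-5-(triethylsilyloxy)cyclopent-3-en-1-ylidene]methyl trifluoromethanesulfonate; 21 methyl (E)-6-(4,4,5,5-tetramethyl-1,3,2-dioxaborolan-2-yl)hex-5-enoate
Product: 22 methyl (5E,7Z)-7-[(2R)-4-chloro-2-[(Z)-oct-2-enyl]-5-oxo-2-(triethylsilyloxy)cyclopent-3-en-1-ylidene]hept-5-enoate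
Conditions: Pd(PPh3)4 (cat.), K3PO4, THF–H2O, 23 °C
Reagents that add atoms: none
Why: The Suzuki–Miyaura coupling runs with retention at both sp2 carbons, zerovalent palladium inserting into the activated C7–OTf bond rather than C10–Cl and the C9 carbonyl holding the alkenylpalladium in place, so C6 should end up cis to C9 (7Z) with the 5E alkene intact.

Step 15
Reactants: 22 methyl (5E,7Z)-7-[(2R)-4-chloro-2-[(Z)-oct-2-enyl]-5-oxo-2-(triethylsilyloxy)cyclopent-3-en-1-ylidene]hept-5-enoate
Product: 23 methyl (5E,7Z)-7-[(2R)-4-chloro-2-hydroxy-2-[(Z)-oct-2-enyl]-5-oxocyclopent-3-en-1-ylidene]hept-5-enoate (target)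
Conditions: HF·pyridine, THF, 0 °C
Reagents that add atoms: none
Why: Fluoride-mediated desilylation under mildly acidic conditions frees the tertiary alcohol without base, to which the cross-conjugated dienone would be sensitive.

Compound list
1 | methoxyallene | COC=C=C | starting material
2 | tert-butyl(1-methoxypropa-1,2-dienyl)dimethylsilane | COC(=C=C)[Si](C)(C)C(C)(C)C | intermediate
3 | tert-butyl[1-methoxy-3-(phenylsulfanyl)propa-1,2-dienyl]dimethylsilane (racemic) | COC(=C=CSc1ccccc1)[Si](C)(C)C(C)(C)C | intermediate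
4 | (E)-1-[tert-butyl(dimethyl)silyl]-3-(phenylsulfanyl)prop-2-en-1-one | O=C(/C=C/Sc1ccccc1)[Si](C)(C)C(C)(C)C | intermediate
5 | (Z)-1-[tert-butyl(dimethyl)silyl]-2-chloro-3-(phenylsulfanyl)prop-2-en-1-one | O=C(/C(Cl)=C/Sc1ccccc1)[Si](C)(C)C(C)(C)C | intermediate
6 | (Z)-non-3-en-1-ol | CCCCC/C=C\CCO | starting material
7 | (Z)-non-3-enoic acid | CCCCC/C=C\CC(=O)O | intermediate
8 | trimethylsilyl (Z)-non-3-enoate | CCCCC/C=C\CC(=O)O[Si](C)(C)C | intermediate
9 | [(4Z)-deca-1,4-dien-2-yl]oxy-trimethylsilane | CCCCC/C=C\CC(=C)O[Si](C)(C)C | intermediate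
10 | lithium (4Z)-deca-1,4-dien-2-olate | CCCCC/C=C\CC(=C)[O-].[Li+] | intermediate
11 | lithium (1Z,7Z)-3-[tert-butyl(dimethyl)silyl]-2-chloro-5-oxo-1-(phenylsulfanyl)trideca-1,7-dien-3-olate (racemic) | CCCCC/C=C\CC(=O)CC([O-])(/C(Cl)=C/Sc1ccccc1)[Si](C)(C)C(C)(C)C.[Li+] | intermediate
12 | 4-[tert-butyl(dimethyl)silyl]oxy-3-chloro-1-[(Z)-oct-2-enyl]-2-(phenylsulfanyl)cyclopent-3-en-1-ol (racemic) | CCCCC/C=C\CC1(O)CC(O[Si](C)(C)C(C)(C)C)=C(Cl)C1Sc1ccccc1 | intermediate
13 | 2-(benzenesulfinyl)-4-[tert-butyl(dimethyl)silyl]oxy-3-chloro-1-[(Z)-oct-2-enyl]cyclopent-3-en-1-ol (racemic) | CCCCC/C=C\CC1(O)CC(O[Si](C)(C)C(C)(C)C)=C(Cl)C1S(=O)c1ccccc1 | intermediate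
14 | 2-chloro-4-hydroxy-4-[(Z)-oct-2-enyl]cyclopent-2-en-1-one (racemic) | CCCCC/C=C\CC1(O)CC(=O)C(Cl)=C1 | intermediate
15 | 2-chloro-4-[(Z)-oct-2-enyl]-4-(triethylsilyloxy)cyclopent-2-en-1-one (racemic) | CCCCC/C=C\CC1(O[Si](CC)(CC)CC)CC(=O)C(Cl)=C1 | intermediate
16 | (1R,4S)-2-chloro-4-[(Z)-oct-2-enyl]-4-(triethylsilyloxy)cyclopent-2-en-1-ol | CCCCC/C=C\C[C@@]1(O[Si](CC)(CC)CC)C=C(Cl)[C@H](O)C1 | intermediate
17 | (4S)-2-chloro-4-[(Z)-oct-2-enyl]-4-(triethylsilyloxy)cyclopent-2-en-1-one | CCCCC/C=C\C[C@@]1(O[Si](CC)(CC)CC)C=C(Cl)C(=O)C1 | intermediate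
18 | (4R,5Z)-2-chloro-5-(hydroxymethylidene)-4-[(Z)-oct-2-enyl]-4-(triethylsilyloxy)cyclopent-2-en-1-one | CCCCC/C=C\C[C@@]1(O[Si](CC)(CC)CC)C=C(Cl)C(=O)/C1=C\O | intermediate
19 | (Z)-[(5R)-3-chloro-2-oxo-5-[(Z)-oct-2-enyl]-5-(triethylsilyloxy)cyclopent-3-en-1-ylidene]methyl trifluoromethanesulfonate | CCCCC/C=C\C[C@@]1(O[Si](CC)(CC)CC)C=C(Cl)C(=O)/C1=C\OS(=O)(=O)C(F)(F)F | intermediate
20 | methyl hex-5-ynoate | C#CCCCC(=O)OC | starting material
21 | methyl (E)-6-(4,4,5,5-tetramethyl-1,3,2-dioxaborolan-2-yl)hex-5-enoate | COC(=O)CCC/C=C/B1OC(C)(C)C(C)(C)O1 | intermediate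
22 | methyl (5E,7Z)-7-[(2R)-4-chloro-2-[(Z)-oct-2-enyl]-5-oxo-2-(triethylsilyloxy)cyclopent-3-en-1-ylidene]hept-5-enoate | CCCCC/C=C\C[C@@]1(O[Si](CC)(CC)CC)C=C(Cl)C(=O)/C1=C\C=C\CCCC(=O)OC | intermediate
23 | methyl (5E,7Z)-7-[(2R)-4-chloro-2-hydroxy-2-[(Z)-oct-2-enyl]-5-oxocyclopent-3-en-1-ylidene]hept-5-enoate | CCCCC/C=C\C[C@@]1(O)C=C(Cl)C(=O)/C1=C\C=C\CCCC(=O)OC | target

Total step count: 15. Longest linear sequence: 12 steps (1 → 3 → 4 → 5 → 12 → 14 → 15 → 16 → 17 → 18 → 19 → 22 → 23).

Steps most likely to fail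

Step 6. Three things may go wrong. After the Brook shift the 2-chloroallyl anion may twist and expel chloride. It may be quenched by proton transfer from the doubly activated C13 position of the open-chain ketone before it closes. The enolate may also add in the conjugate sense.

The fallback brings in chlorine only after the ring is made; it sets out from 4 and 9 and comes back at 14. Acylsilane 4 and enolate 10 released from 9 are joined under the conditions of step 6, the chlorine-free form of the annulation. This gives 4-[tert-butyl(dimethyl)silyl]oxy-1-[(Z)-oct-2-enyl]-2-(phenylsulfanyl)cyclopent-3-en-1-ol F1. m-CPBA at −78 °C gives the sulfoxide 2-(benzenesulfinyl)-4-[tert-butyl(dimethyl)silyl]oxy-1-[(Z)-oct-2-enyl]cyclopent-3-en-1-ol F2. With Et3N·3HF this collapses to 4-hydroxy-4-[(Z)-oct-2-enyl]cyclopent-2-en-1-one F3. Nucleophilic epoxidation (H2O2, NaOH, MeOH, 0 °C) leaves the isolated alkene alone and gives 4-hydroxy-4-[(Z)-oct-2-enyl]-6-oxabicyclo[3.1.0]hexan-2-one F4. HCl in THF then converts F4 into 14 by chloride attack at C10 and loss of water.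

Step 12. The geometry may erode through sulfonylation of the open, non-chelated enolate or through addition–elimination on the activated triflate, and sulfonylation at the ring oxygen may compete.

The fallback joins the chain by aldol addition and dehydration; it sets out from 17 and comes back at 22. Cross metathesis of methyl hex-5-enoate with crotonaldehyde (second-generation Hoveyda–Grubbs catalyst) gives methyl (E)-7-oxohept-5-enoate F5. The lithium enolate of 17 (LiN(iPr)2, THF, −78 °C) adds to F5 and gives the aldol methyl (E)-7-[(2S)-4-chloro-2-[(Z)-oct-2-enyl]-5-oxo-2-(triethylsilyloxy)cyclopent-3-en-1-yl]-7-hydroxyhept-5-enoate F6. MsCl and Et3N give its methanesulfonate F7. DBU eliminates F7 to 22 together with methyl (5E,7E)-7-[(2R)-4-chloro-2-[(Z)-oct-2-enyl]-5-oxo-2-(triethylsilyloxy)cyclopent-3-en-1-ylidene]hept-5-enoate F8. The isomers are separated by HPLC, and F8 is re-equilibrated by irradiation and recycled.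

Step 9. Reagent control may be incomplete against the facial bias of the substrate, the borane may attack the chain alkene, or the two diastereomers may not separate.

The fallback replaces the chemical differentiation by a physical one; it sets out from 15 and comes back at 17. Racemic 15 is resolved by preparative chromatography on a chiral stationary phase (amylose tris(3,5-dimethylphenylcarbamate)), and the S enantiomer collected is 17. This also makes step 10 unnecessary. The fallback makes no new compound (F0).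

Further compounds
F1 | step 6 | 4-[tert-butyl(dimethyl)silyl]oxy-1-[(Z)-oct-2-enyl]-2-(phenylsulfanyl)cyclopent-3-en-1-ol (racemic) | CCCCC/C=C\CC1(O)CC(O[Si](C)(C)C(C)(C)C)=CC1Sc1ccccc1
F2 | step 6 | 2-(benzenesulfinyl)-4-[tert-butyl(dimethyl)silyl]oxy-1-[(Z)-oct-2-enyl]cyclopent-3-en-1-ol (racemic) | CCCCC/C=C\CC1(O)CC(O[Si](C)(C)C(C)(C)C)=CC1S(=O)c1ccccc1
F3 | step 6 | 4-hydroxy-4-[(Z)-oct-2-enyl]cyclopent-2-en-1-one (racemic) | CCCCC/C=C\CC1(O)CC(=O)C=C1
F4 | step 6 | 4-hydroxy-4-[(Z)-oct-2-enyl]-6-oxabicyclo[3.1.0]hexan-2-one (racemic) | CCCCC/C=C\CC1(O)CC(=O)C2OC12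
F5 | step 12 | methyl (E)-7-oxohept-5-enoate | COC(=O)CCC/C=C/C=O
F6 | step 12 | methyl (E)-7-[(2S)-4-chloro-2-[(Z)-oct-2-enyl]-5-oxo-2-(triethylsilyloxy)cyclopent-3-en-1-yl]-7-hydroxyhept-5-enoate | CCCCC/C=C\C[C@@]1(O[Si](CC)(CC)CC)C=C(Cl)C(=O)C1C(O)/C=C/CCCC(=O)OC
F7 | step 12 | methyl (E)-7-[(2S)-4-chloro-2-[(Z)-oct-2-enyl]-5-oxo-2-(triethylsilyloxy)cyclopent-3-en-1-yl]-7-(methylsulfonyloxy)hept-5-enoate | CCCCC/C=C\C[C@@]1(O[Si](CC)(CC)CC)C=C(Cl)C(=O)C1C(OS(C)(=O)=O)/C=C/CCCC(=O)OC
F8 | step 12 | methyl (5E,7E)-7-[(2R)-4-chloro-2-[(Z)-oct-2-enyl]-5-oxo-2-(triethylsilyloxy)cyclopent-3-en-1-ylidene]hept-5-enoate | CCCCC/C=C\C[C@@]1(O[Si](CC)(CC)CC)C=C(Cl)C(=O)/C1=C/C=C/CCCC(=O)OC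
F0 | step 9 | none | none
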